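Readings and results are simulated for an exercise; noise was put on by code.

Count the allowed 20 min in peak times, not in minutes.

| flask | starting complex | incoming ligand | remark | time |
|---|---|---|---|---|
| red | 0.30 M | 0.87 equiv | run made earlier |  |
| amber | 0.30 M | 2 equiv | run made earlier |  |
| grey | 0.60 M | 1.3 equiv | run made earlier |  |
| flask | 0.30 M | 1.30 equiv |  | 20 min |

- red (time / min: complex with one exchanged / %): 0.200: 5.4; 1.00: 9.4; 4.00: 6.6; 20.0: 7.0
- amber (time / min: complex with one exchanged / %): 0.200: 11.9; 1.00: 10.2; 4.00: 4.6; 20.0: 5.7
- grey (time / min: complex with one exchanged / %): 0.200: 12.5; 1.00: 8.5; 4.00: 5.2; 20.0: 3.4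

(each reading ± 1 percentage point)

- what was read earlier has a scatter of 1 percentage point, one standard deviation

- time up to 20 min at which complex with one exchanged stands highest
- the amount of complex with one exchanged, in percent of the starting complex charged, at that time

For the complex with one exchanged, an intermediate of consecutive steps, to stand highest at the end of this flask, the readings would have to be still climbing late, with a peak time near 20 min. The runs read otherwise: the red run reads highest at 1.00 min, and the amber run, charged with more incoming ligand, at its first reading, 0.200 min. So I take the peak time as inverse to the charged ligand concentration. The red run reads 15.7 M·s for peak time times charged concentration of incoming ligand, which I call the ligand exposure E. Dividing E by the charge of this flask puts its peak near 0.669 min, so 20 min is about 29.9 peak times where the opposite outcome needs about one. This is a coarse estimate, since E comes from widely spaced readings that each carry a scatter of 1 percentage point.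

The forecast gives 11 % at 0.5 min, earlier than my reckoning: “Scaling time roughly inversely with ligand concentration puts its peak near 0.5 min”.

The flask gives 11.6 % at 0.446 min, earlier than E put it, and stands lower at its end, with 7.24 % at 20.0 min.

    incoming ligand → decomposed reagent (k = 0.00637 s⁻¹)
    complex with one exchanged + incoming ligand → leaving ligand + complex with two exchanged (k = 0.0961 L mol⁻¹ s⁻¹)
    complex with two exchanged + incoming ligand → leaving ligand + complex with three exchanged (k = 0.199 L mol⁻¹ s⁻¹)
    starting complex ⇌ dormant form (K = 1.30, k = 0.0322 s⁻¹)
    2 starting complex → homo dimer (k = 0.0673 L mol⁻¹ s⁻¹)
    starting complex + incoming ligand → leaving ligand + complex with one exchanged (k = 0.0443 L mol⁻¹ s⁻¹)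

With concentrations as charged in this flask, the complex with one exchanged has a half-life of 0.31 min by its onward step, shorter than the 0.67 min of starting complex by the step that makes it. At 0.826 min in this flask it is made at 0.750 of the rate at which it is used up, each step taken net.

For the neighbour with 3.20 equiv of incoming ligand, E gives a peak near 0.272 min, about 73.6 peak times inside 20 min, so I expect its highest point long before its end. That neighbour gives 16.0 % at best and 2.99 % at 20.0 min.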